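Ring B (B1 biaryl carbon, B2 phenethyl carbon, B3 C=O, B4 C–OH, B5 C–CH3, B6 C=O) is disconnected at the B2–B3 bond. Atoms B3–B6 show the O, O, CH3, O sequence of a C-methylated squaric ester, and B1=B2 is an alkene that already carries the finished ring A on B1. Heating racemic cyclobutenone 22, a 2,4-dimethoxy-3-methylcyclobut-2-enone whose C4 bears the (E)-1-aryl-4-phenylbut-1-enyl group, should open the four-membered ring to a dienylketene that closes B2–B3 and aromatises. One operation thus builds ring B and the fully ortho-substituted biaryl 25; oxidation and ether hydrolysis then give the bis(hydroxyquinone).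

Key step: step 12

Assumption: the target SMILES carries no stereodescriptor, so the hindered biaryl axis is formed without control; chiral intermediates 18–22 and 24 are racemic, one enantiomer drawn. Ar = 2,4,5-trimethoxy-6-[2-(2-methoxyphenyl)ethyl]-3-methylphenyl (ring A with its side chain).

Step 1
Reactants: 1 2-methoxybenzyl chloride
Product: 2 (2-methoxybenzyl)triphenylphosphonium chloride
Conditions: PPh3, toluene, reflux
Reagents that add atoms: triphenylphosphine, c1ccc(cc1)P(c1ccccc1)c1ccccc1
Why: SN2 quaternisation of PPh3 by a primary benzylic chloride should give the crystalline salt.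

Step 2
Reactants: 2 (2-methoxybenzyl)triphenylphosphonium chloride; 3 3,5-dimethoxy-4-methylbenzaldehyde
Product: 5 1,3-dimethoxy-5-[2-(2-methoxyphenyl)ethenyl]-2-methylbenzene (E/Z mixture), via phosphorus ylide 4 (not isolated)
Conditions: KOtBu, THF, 0 °C; then 3, 0 °C to rt
Reagents that add atoms: none
Why: Wittig olefination with the semistabilised benzylic ylide should give the stilbene as an E/Z mixture, which is immaterial because the double bond is hydrogenated in step 3.

Step 3
Reactants: 5 1,3-dimethoxy-5-[2-(2-methoxyphenyl)ethenyl]-2-methylbenzene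
Product: 6 1,3-dimethoxy-5-[2-(2-methoxyphenyl)ethyl]-2-methylbenzene
Conditions: H2 (1 atm), 10% Pd/C, EtOAc, rt
Reagents that add atoms: none
Why: Catalytic hydrogenation over palladium should saturate the stilbene double bond without touching the aryl methyl ethers.

Step 4
Reactants: 6 1,3-dimethoxy-5-[2-(2-methoxyphenyl)ethyl]-2-methylbenzene
Product: 8 2,4-dimethoxy-6-[2-(2-methoxyphenyl)ethyl]-3-methylbenzaldehyde, via iminium chloride 7 (not isolated)
Conditions: POCl3, DMF, 0 to 70 °C; then H2O
Reagents that add atoms: N,N-dimethylformamide, CN(C)C=O; water, O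
Why: Vilsmeier–Haack formylation; the weak chloroiminium electrophile should attack only one of the two equivalent ring A positions lying ortho to one methoxy group and para to the other, the monomethoxy ring being too poor a nucleophile.

Step 5
Reactants: 8 2,4-dimethoxy-6-[2-(2-methoxyphenyl)ethyl]-3-methylbenzaldehyde
Product: 10 2,4-dimethoxy-6-[2-(2-methoxyphenyl)ethyl]-3-methylphenol, via aryl formate 9 (not isolated)
Conditions: mCPBA, CH2Cl2, 0 °C to rt; then K2CO3, MeOH, rt
Reagents that add atoms: meta-chloroperbenzoic acid, OOC(=O)c1cccc(Cl)c1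
Why: Dakin-type Baeyer–Villiger oxidation, in which the electron-rich aryl group migrates to oxygen, followed by methanolysis of the formate should replace the formyl group by hydroxyl.

Step 6
Reactants: 10 2,4-dimethoxy-6-[2-(2-methoxyphenyl)ethyl]-3-methylphenol
Product: 11 1,3,4-trimethoxy-5-[2-(2-methoxyphenyl)ethyl]-2-methylbenzene
Conditions: MeI, K2CO3, DMF, rt
Reagents that add atoms: iodomethane, CI
Why: Williamson etherification of the phenoxide with MeI should proceed despite the two flanking substituents.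

Step 7
Reactants: 11 1,3,4-trimethoxy-5-[2-(2-methoxyphenyl)ethyl]-2-methylbenzene
Product: 12 1-iodo-2,4,5-trimethoxy-6-[2-(2-methoxyphenyl)ethyl]-3-methylbenzene (Ar–I)
Conditions: NIS (1.05 equiv), CF3CO2H (cat.), MeCN, 0 °C to rt
Reagents that add atoms: N-iodosuccinimide, O=C1CCC(=O)N1I
Why: Electrophilic aromatic iodination at the single free position of ring A, which is ortho and para to methoxy groups on a ring with five donor substituents, should outpace attack on the monomethoxy ring when one equivalent of NIS is used.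

Step 8
Reactants: 12 Ar–I; 13 4-phenyl-1-butyne
Product: 14 1-Ar-4-phenylbut-1-yne
Conditions: PdCl2(PPh3)2 (5 mol%), CuI (10 mol%), Et3N, DMF, 70 °C
Reagents that add atoms: none
Why: Sonogashira coupling; aryl iodides add oxidatively to zerovalent palladium even when electron-rich and flanked by two ortho substituents, and the terminal alkyne is unhindered.

Step 9
Reactants: 14 1-Ar-4-phenylbut-1-yne
Product: 15 tributyl[(1E)-1-Ar-4-phenylbut-1-en-1-yl]stannane
Conditions: Bu3SnH (1.5 equiv, slow addition), Pd(PPh3)4 (5 mol%), THF, 0 °C to rt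
Reagents that add atoms: tributyltin hydride, CCCC[SnH](CCCC)CCCC
Why: Palladium-catalysed hydrostannation adds H and Sn syn across the alkyne, and ortho substituents on the aryl group steer tin to the aryl-bearing carbon, which should give the E alkenylstannane with tin cis to the vinylic hydrogen.

Step 10
Reactants: 15 tributyl[(1E)-1-Ar-4-phenylbut-1-en-1-yl]stannane; 16 dimethyl squarate
Product: 19 4-[(1E)-1-Ar-4-phenylbut-1-en-1-yl]-2,3,4-trimethoxycyclobut-2-en-1-one (racemic), via alkenyllithium 17 (not isolated), via lithium alkoxide 18 (not isolated)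
Conditions: n-BuLi, THF, −78 °C; then 16, THF, −78 °C; then MeOTf, −78 to 0 °C
Reagents that add atoms: methyl trifluoromethanesulfonate, COS(=O)(=O)C(F)(F)F
Why: Tin–lithium exchange with retention of alkene geometry, 1,2-addition of the alkenyllithium to one of the two equivalent squarate carbonyls and O-methylation of the tertiary alkoxide by the triflate should follow in one flask; the new quaternary carbon forms as a racemate.

Step 11
Reactants: 19 4-[(1E)-1-Ar-4-phenylbut-1-en-1-yl]-2,3,4-trimethoxycyclobut-2-en-1-one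
Product: 22 4-[(1E)-1-Ar-4-phenylbut-1-en-1-yl]-2,4-dimethoxy-3-methylcyclobut-2-en-1-one (racemic), via lithium alkoxide 20 (not isolated), via trifluoroacetate 21 (not isolated)
Conditions: MeLi, THF, −78 °C; then (CF3CO)2O, −78 °C; then aq. NaHCO3
Reagents that add atoms: methyllithium, [Li]C
Why: 1,2-Addition of MeLi to the carbonyl, trifluoroacetylation of the new alkoxide and ionisation give an allyl cation stabilised by the distal methoxy group, so hydrolysis at that carbon (a 1,3-carbonyl transposition) should place methyl next to the quaternary carbon and methoxy next to the new carbonyl, the existing stereocentre being untouched.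

Step 12
Reactants: 22 4-[(1E)-1-Ar-4-phenylbut-1-en-1-yl]-2,4-dimethoxy-3-methylcyclobut-2-en-1-one
Product: 25 5-Ar-2,4-dimethoxy-3-methyl-6-(2-phenylethyl)phenol (biaryl; ring B as 4-methoxyphenol), via dienylketene 23 (not isolated), via cyclohexadienone 24 (not isolated)
Conditions: toluene (degassed), 110 °C, Ar
Reagents that add atoms: none
Why: Heating should trigger a four-electron conrotatory opening of the cyclobutenone C1–C4 bond in which the C4 methoxy donor turns outward and the alkenyl group inward, giving dienylketene 23 with the ketene and alkene termini cis. A six-electron disrotatory electrocyclisation then joins the ketene carbon (B3) to the alkene CH (B2), closing the six-membered ring B as cyclohexadienone 24, and enolisation aromatises it to the 4-methoxyphenol 25. The closest known reaction type is the thermal ring expansion of squarate-derived 4-alkenyl-4-alkoxycyclobutenones to hydroquinone monoethers. No stereocentre results: C4 of 22 becomes sp2 B6, the transient sp3 B2 of 24 is lost on tautomerisation, and the hindered axis forms as a racemate. The step needs torquoselectivity and regiochemistry; the oxygen donor on C4 secures the first, and the second is already written into 22 (methoxy carbon next to the carbonyl, methyl carbon next to C4), so only one arene can form. The E alkene keeps hydrogen on the inner face of B2 and ring A sits on B1 as a twisted bystander, so the bond forms at the least crowded terminus; any Z isomer would converge on the same product because B2 loses its hydrogen.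

Step 13
Reactants: 25 5-Ar-2,4-dimethoxy-3-methyl-6-(2-phenylethyl)phenol
Product: 26 2-methoxy-3-methyl-6-(2-phenylethyl)-5-{4-methoxy-5-methyl-2-[2-(2-methoxyphenyl)ethyl]-3,6-dioxocyclohexa-1,4-dien-1-yl}cyclohexa-2,5-diene-1,4-dione
Conditions: (NH4)2Ce(NO3)6 (5 equiv), MeCN–H2O (3:1), 0 °C
Reagents that add atoms: water, O
Why: Oxidative demethylation by the one-electron oxidant should turn the 4-methoxyphenol of ring B and the para-dimethoxy pair of ring A into 1,4-benzoquinones, water supplying the new carbonyl oxygens, while the third methoxy group of each ring and the monomethoxy distal ring remain.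

Step 14
Reactants: 26 bis(methoxyquinone)
Product: 27 2-hydroxy-3-methyl-6-(2-phenylethyl)-5-{4-hydroxy-5-methyl-2-[2-(2-methoxyphenyl)ethyl]-3,6-dioxocyclohexa-1,4-dien-1-yl}cyclohexa-2,5-diene-1,4-dione (target)
Conditions: 2 M NaOH (aq), THF–MeOH, rt, Ar; then 1 M HCl
Reagents that add atoms: sodium hydroxide, [Na+].[OH-]
Why: Addition–elimination of hydroxide at the methoxy-bearing vinylogous ester carbon of each 2-methoxy-1,4-benzoquinone should give the base-stable hydroxyquinone anions, which acid returns to the neutral target; the aryl methyl ether of the distal ring is inert.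

Compound list
1 | 2-methoxybenzyl chloride | COc1ccccc1CCl | starting material
2 | (2-methoxybenzyl)triphenylphosphonium chloride | COc1ccccc1C[P+](c1ccccc1)(c1ccccc1)c1ccccc1.[Cl-] | intermediate
3 | 3,5-dimethoxy-4-methylbenzaldehyde | Cc1c(OC)cc(C=O)cc1OC | starting material
4 | (2-methoxybenzylidene)triphenylphosphorane | COc1ccccc1C=P(c1ccccc1)(c1ccccc1)c1ccccc1 | intermediate (not isolated)
5 | 1,3-dimethoxy-5-[2-(2-methoxyphenyl)ethenyl]-2-methylbenzene, E/Z mixture | COc1ccccc1C=Cc1cc(OC)c(C)c(OC)c1 | intermediate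
6 | 1,3-dimethoxy-5-[2-(2-methoxyphenyl)ethyl]-2-methylbenzene | COc1ccccc1CCc1cc(OC)c(C)c(OC)c1 | intermediate
7 | N,N-dimethyliminium chloride of aldehyde 8 | COc1ccccc1CCc1cc(OC)c(C)c(OC)c1C=[N+](C)C.[Cl-] | intermediate (not isolated)
8 | 2,4-dimethoxy-6-[2-(2-methoxyphenyl)ethyl]-3-methylbenzaldehyde | COc1ccccc1CCc1cc(OC)c(C)c(OC)c1C=O | intermediate
9 | 2,4-dimethoxy-6-[2-(2-methoxyphenyl)ethyl]-3-methylphenyl formate | COc1ccccc1CCc1cc(OC)c(C)c(OC)c1OC=O | intermediate (not isolated)
10 | 2,4-dimethoxy-6-[2-(2-methoxyphenyl)ethyl]-3-methylphenol | COc1ccccc1CCc1cc(OC)c(C)c(OC)c1O | intermediate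
11 | 1,3,4-trimethoxy-5-[2-(2-methoxyphenyl)ethyl]-2-methylbenzene | COc1ccccc1CCc1cc(OC)c(C)c(OC)c1OC | intermediate
12 | 1-iodo-2,4,5-trimethoxy-6-[2-(2-methoxyphenyl)ethyl]-3-methylbenzene (Ar–I) | COc1ccccc1CCc1c(I)c(OC)c(C)c(OC)c1OC | intermediate
13 | 4-phenyl-1-butyne | C#CCCc1ccccc1 | starting material
14 | 1-Ar-4-phenylbut-1-yne | COc1ccccc1CCc1c(C#CCCc2ccccc2)c(OC)c(C)c(OC)c1OC | intermediate
15 | tributyl[(1E)-1-Ar-4-phenylbut-1-en-1-yl]stannane | CCCC[Sn](CCCC)(CCCC)/C(=C/CCc1ccccc1)c1c(CCc2ccccc2OC)c(OC)c(OC)c(C)c1OC | intermediate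
16 | dimethyl squarate | COC1=C(OC)C(=O)C1=O | starting material
17 | [(1Z)-1-Ar-4-phenylbut-1-en-1-yl]lithium (Li cis to the vinylic H) | [Li]/C(=C/CCc1ccccc1)c1c(CCc2ccccc2OC)c(OC)c(OC)c(C)c1OC | intermediate (not isolated)
18 | lithium 1-[(1E)-1-Ar-4-phenylbut-1-en-1-yl]-2,3-dimethoxy-4-oxocyclobut-2-en-1-olate, racemic | COC1=C(OC)[C@](O[Li])(/C(=C/CCc2ccccc2)c2c(CCc3ccccc3OC)c(OC)c(OC)c(C)c2OC)C1=O | intermediate (not isolated)
19 | 4-[(1E)-1-Ar-4-phenylbut-1-en-1-yl]-2,3,4-trimethoxycyclobut-2-en-1-one, racemic | COC1=C(OC)[C@](OC)(/C(=C/CCc2ccccc2)c2c(CCc3ccccc3OC)c(OC)c(OC)c(C)c2OC)C1=O | intermediate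
20 | lithium 4-[(1E)-1-Ar-4-phenylbut-1-en-1-yl]-2,3,4-trimethoxy-1-methylcyclobut-2-en-1-olate, diastereomer mixture | COC1=C(OC)[C@](OC)(/C(=C/CCc2ccccc2)c2c(CCc3ccccc3OC)c(OC)c(OC)c(C)c2OC)C1(C)O[Li] | intermediate (not isolated)
21 | trifluoroacetate ester of the alcohol corresponding to 20 | COC1=C(OC)[C@](OC)(/C(=C/CCc2ccccc2)c2c(CCc3ccccc3OC)c(OC)c(OC)c(C)c2OC)C1(C)OC(=O)C(F)(F)F | intermediate (not isolated)
22 | 4-[(1E)-1-Ar-4-phenylbut-1-en-1-yl]-2,4-dimethoxy-3-methylcyclobut-2-en-1-one, racemic | COC1=C(C)[C@@](OC)(/C(=C/CCc2ccccc2)c2c(CCc3ccccc3OC)c(OC)c(OC)c(C)c2OC)C1=O | intermediate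
23 | (3E,5E)-5-Ar-2,4-dimethoxy-3-methyl-8-phenylocta-1,3,5-trien-1-one (dienylketene) | O=C=C(OC)/C(C)=C(OC)\C(=C\CCc1ccccc1)c1c(CCc2ccccc2OC)c(OC)c(OC)c(C)c1OC | intermediate (not isolated)
24 | 5-Ar-2,4-dimethoxy-3-methyl-6-(2-phenylethyl)cyclohexa-2,4-dien-1-one, racemic | COC1=C(C)C(OC)=C(c2c(CCc3ccccc3OC)c(OC)c(OC)c(C)c2OC)[C@H](CCc2ccccc2)C1=O | intermediate (not isolated)
25 | 5-Ar-2,4-dimethoxy-3-methyl-6-(2-phenylethyl)phenol | COc1ccccc1CCc1c(-c2c(CCc3ccccc3)c(O)c(OC)c(C)c2OC)c(OC)c(C)c(OC)c1OC | intermediate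
26 | bis(methoxyquinone), name as in step 13 | COc1ccccc1CCC1=C(C2=C(CCc3ccccc3)C(=O)C(OC)=C(C)C2=O)C(=O)C(C)=C(OC)C1=O | intermediate
27 | bis(hydroxyquinone), name as in step 14 | COc1ccccc1CCC1=C(C2=C(CCc3ccccc3)C(=O)C(O)=C(C)C2=O)C(=O)C(C)=C(O)C1=O | target

Total step count: 14. Longest linear sequence: 14 steps (1 to 27); 13 and 16 enter at steps 8 and 10.

Steps most likely to fail

Step 12. The six-electron closure onto B2 may be slower than dimerisation or decomposition of the dienylketene, because the perpendicular, fully substituted ring A on B1 crowds the s-cis conformer. The fallback forms the aryl–aryl bond by Suzuki–Miyaura coupling of two complete arenes; it sets out from 3 and 12 and comes back at 26. Aldehyde 3 is condensed with the ylide from benzyltriphenylphosphonium chloride (KOtBu, THF) to 1,3-dimethoxy-2-methyl-5-(2-phenylethenyl)benzene F1 and hydrogenated (H2, 10% Pd/C) to 1,3-dimethoxy-2-methyl-5-(2-phenylethyl)benzene F2. Bromination (NBS, MeCN) gives 1-bromo-2,4-dimethoxy-3-methyl-6-(2-phenylethyl)benzene F3, copper-mediated methoxylation (NaOMe, CuBr, DMF–MeOH, 110 °C) gives 1,3,4-trimethoxy-2-methyl-5-(2-phenylethyl)benzene F4, and iodination of its only free ring position (NIS, CF3CO2H) gives 1-iodo-2,4,5-trimethoxy-3-methyl-6-(2-phenylethyl)benzene F5; the distal ring is plain phenyl, so no site competition arises. Iodide 12 is borylated (pinacolborane, Pd(OAc)2, SPhos, Et3N, dioxane, 80 °C) to 2-Ar-4,4,5,5-tetramethyl-1,3,2-dioxaborolane F6. Coupling of F5 with F6 (Pd(OAc)2, SPhos, K3PO4, toluene–H2O, 100 °C) should give the heptamethoxy biaryl F7, and (NH4)2Ce(NO3)6 oxidises both trimethoxy rings of F7 to 26.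

Step 11. Ionisation may occur at the wrong carbon (loss of the methoxy group on the quaternary, alkene-bearing carbon), or MeLi may add in conjugate fashion; either would scramble the oxygen/methyl pattern. The fallback fixes that pattern on the four-membered ring before the alkenyl group arrives; it sets out from 16 and 15 and comes back at 22. MeLi is added to 16 (THF, −78 °C) to give 4-hydroxy-2,3-dimethoxy-4-methylcyclobut-2-en-1-one F8. Treatment with (CF3CO)2O and then MeOH converts it into the monoacetal 3,4,4-trimethoxy-2-methylcyclobut-2-en-1-one F9, whose only carbonyl lies next to the methyl-bearing carbon. Alkenyllithium 17, made from 15 as in step 10, adds to that carbonyl to give 1-[(1E)-1-Ar-4-phenylbut-1-en-1-yl]-3,4,4-trimethoxy-2-methylcyclobut-2-en-1-ol F10. Dilute aqueous HCl in THF at 0 °C unmasks the ketone to 4-[(1E)-1-Ar-4-phenylbut-1-en-1-yl]-4-hydroxy-2-methoxy-3-methylcyclobut-2-en-1-one F11, and MeI with Ag2O and K2CO3 in MeCN methylates the hydroxyl to 22.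

Step 7. Iodination may compete at the position para to the methoxy group of the distal ring, or go on to a second iodination. The fallback completes ring A before the second electron-rich ring is attached; it sets out from 3 and 2 and comes back at 12. Aldehyde 3 is brominated (NBS, MeCN) to 2-bromo-3,5-dimethoxy-4-methylbenzaldehyde F12, methoxylated (NaOMe, CuBr, DMF–MeOH, 100 °C) to 2,3,5-trimethoxy-4-methylbenzaldehyde F13 and iodinated at its last free position (NIS, CF3CO2H, MeCN, reflux) to 2-iodo-3,5,6-trimethoxy-4-methylbenzaldehyde F14. Wittig reaction of F14 with ylide 4 (from 2, KOtBu, THF) gives 1-iodo-2,4,5-trimethoxy-6-[2-(2-methoxyphenyl)ethenyl]-3-methylbenzene F15, and diimide (TsNHNH2, NaOAc, THF–H2O, reflux) reduces the alkene without touching the C–I bond, giving 12.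

Further compounds
F1 | step 12 | 1,3-dimethoxy-2-methyl-5-(2-phenylethenyl)benzene, E/Z mixture | COc1cc(C=Cc2ccccc2)cc(OC)c1C
F2 | step 12 | 1,3-dimethoxy-2-methyl-5-(2-phenylethyl)benzene | COc1cc(CCc2ccccc2)cc(OC)c1C
F3 | step 12 | 1-bromo-2,4-dimethoxy-3-methyl-6-(2-phenylethyl)benzene | COc1cc(CCc2ccccc2)c(Br)c(OC)c1C
F4 | step 12 | 1,3,4-trimethoxy-2-methyl-5-(2-phenylethyl)benzene | COc1cc(CCc2ccccc2)c(OC)c(OC)c1C
F5 | step 12 | 1-iodo-2,4,5-trimethoxy-3-methyl-6-(2-phenylethyl)benzene | COc1c(I)c(CCc2ccccc2)c(OC)c(OC)c1C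
F6 | step 12 | 2-Ar-4,4,5,5-tetramethyl-1,3,2-dioxaborolane | COc1ccccc1CCc1c(B2OC(C)(C)C(C)(C)O2)c(OC)c(C)c(OC)c1OC
F7 | step 12 | heptamethoxy biaryl (O-methyl ether of 25 at B3) | COc1ccccc1CCc1c(-c2c(CCc3ccccc3)c(OC)c(OC)c(C)c2OC)c(OC)c(C)c(OC)c1OC
F8 | step 11 | 4-hydroxy-2,3-dimethoxy-4-methylcyclobut-2-en-1-one, racemic | COC1=C(OC)[C@](C)(O)C1=O
F9 | step 11 | 3,4,4-trimethoxy-2-methylcyclobut-2-en-1-one | COC1=C(C)C(=O)C1(OC)OC
F10 | step 11 | 1-[(1E)-1-Ar-4-phenylbut-1-en-1-yl]-3,4,4-trimethoxy-2-methylcyclobut-2-en-1-ol, racemic | COC1=C(C)[C@@](O)(/C(=C/CCc2ccccc2)c2c(CCc3ccccc3OC)c(OC)c(OC)c(C)c2OC)C1(OC)OC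
F11 | step 11 | 4-[(1E)-1-Ar-4-phenylbut-1-en-1-yl]-4-hydroxy-2-methoxy-3-methylcyclobut-2-en-1-one, racemic | COC1=C(C)[C@@](O)(/C(=C/CCc2ccccc2)c2c(CCc3ccccc3OC)c(OC)c(OC)c(C)c2OC)C1=O
F12 | step 7 | 2-bromo-3,5-dimethoxy-4-methylbenzaldehyde | Cc1c(OC)cc(C=O)c(Br)c1OC
F13 | step 7 | 2,3,5-trimethoxy-4-methylbenzaldehyde | Cc1c(OC)cc(C=O)c(OC)c1OC
F14 | step 7 | 2-iodo-3,5,6-trimethoxy-4-methylbenzaldehyde | Cc1c(OC)c(I)c(C=O)c(OC)c1OC
F15 | step 7 | 1-iodo-2,4,5-trimethoxy-6-[2-(2-methoxyphenyl)ethenyl]-3-methylbenzene, E/Z mixture | COc1ccccc1C=Cc1c(I)c(OC)c(C)c(OC)c1OC
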